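**Retrosynthetic overview**
1. Kanzonol L ⇐ two deprotections ⇐ protected isoflavone. The C3–C1′ bond is cut (Suzuki–Miyaura) into a 3-iodochromone (rings A and C, both prenyl groups in place) and a chromen-8-yl boronate (ring B with its fused pyran ring D).
2. Ring D ⇐ key step: the bond between the gem-dimethyl carbon C2 and the vinylic carbon C3 of the pyran ring is formed by cycloisomerization of an ortho-ethynylaryl isopropyl ether (1,5-hydride shift, then C–C closure).
3. Enabling feature: in ring D, C2 carries two methyls and the ring oxygen O1, and C3=C4 is a cis styrenyl olefin whose C4 sits on ring-B carbon C3′ between the oxygen-bearing carbons C2′ and C4′. O1–C2(CH3)2 is thus an isopropyl ether less one hydride and C3=C4 an ethynyl group plus that hydride, with the methine hydrogen five atoms from C4.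
4. 3-Iodochromone ⇐ enaminone iodocyclization ⇐ bis-MOM ether ⇐ C,C-diprenylated 2,4,6-trihydroxyacetophenone. Alkyne precursor ⇐ 2-iodoresorcinol by mono-isopropylation, para-bromination, pivaloylation and Sonogashira coupling.
5. Order of ring formation: ring D on ring B (step 6), ring C on ring A (step 11), then the two bicycles are joined (step 12).

Key step: step 6

Assumption: Kanzonol L has no stereocentre, so only olefin geometries are handled (the ring-held cis C3=C4 bond of ring D and the E-enaminone 12); 2-iodoresorcinol and 2,4,6-trihydroxyacetophenone are taken as commercial.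

**Route**

Step 1
Reactants: 1 2-iodoresorcinol (2-iodobenzene-1,3-diol)
Product: 2 2-iodo-3-isopropoxyphenol
Conditions: 2-bromopropane (1.0 equiv), K2CO3 (1.0 equiv), DMF, 50 °C; unreacted 1 recovered
Reagents that add atoms: 2-bromopropane, CC(C)Br
Why: Williamson ether synthesis on a symmetric diol, so the first alkylation can give only one mono-ether and is held there by limiting halide and base.

Step 2
Reactants: 2 2-iodo-3-isopropoxyphenol
Product: 3 4-bromo-2-iodo-3-isopropoxyphenol
Conditions: N-bromosuccinimide (1.0 equiv), MeCN, −20 °C → 0 °C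
Reagents that add atoms: N-bromosuccinimide, O=C1CCC(=O)N1Br
Why: Electrophilic aromatic bromination should go para to the free hydroxyl (the strongest donor), a position also ortho to the isopropoxy group, while the carbon between the two oxygens is blocked by iodine.

Step 3
Reactants: 3 4-bromo-2-iodo-3-isopropoxyphenol
Product: 4 4-bromo-2-iodo-3-isopropoxyphenyl pivalate
Conditions: pivaloyl chloride, Et3N, DMAP (cat.), CH2Cl2, 0 °C → rt
Reagents that add atoms: pivaloyl chloride, CC(C)(C)C(=O)Cl
Why: O-acylation of the phenol gives an ester oxygen that has no C–H on the atom bound to it and little nucleophilicity, which is what step 6 needs on this side of the alkyne.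

Step 4
Reactants: 4 4-bromo-2-iodo-3-isopropoxyphenyl pivalate
Product: 5 4-bromo-3-isopropoxy-2-[(trimethylsilyl)ethynyl]phenyl pivalate
Conditions: ethynyltrimethylsilane, Pd(PPh3)2Cl2 (cat.), CuI (cat.), Et3N/THF, 45 °C
Reagents that add atoms: ethynyltrimethylsilane, C#C[Si](C)(C)C
Why: Sonogashira coupling, chemoselective because oxidative addition of zerovalent palladium to the C–I bond is much faster than to the C–Br bond, which is kept for step 7.

Step 5
Reactants: 5 4-bromo-3-isopropoxy-2-[(trimethylsilyl)ethynyl]phenyl pivalate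
Product: 6 4-bromo-2-ethynyl-3-isopropoxyphenyl pivalate
Conditions: Bu4NF, AcOH, THF, 0 °C
Reagents that add atoms: none
Why: Fluoride-induced protodesilylation of the alkynylsilane, buffered with acetic acid so that the aryl ester survives.

Step 6
Reactants: 6 4-bromo-2-ethynyl-3-isopropoxyphenyl pivalate
Product: 7 8-bromo-2,2-dimethyl-2H-chromen-5-yl pivalate
Conditions: [(XPhos)Au(NCMe)]SbF6 (5 mol %), MeNO2, 4 Å molecular sieves, 80 °C
Reagents that add atoms: none
Why: Proposed new method: π-coordination of the cationic monovalent gold centre makes the aryl-bound alkyne carbon electrophilic, the isopropoxy methine C–H five atoms away delivers hydride to it through a six-membered transition state (1,5-hydride shift), and the resulting aryloxocarbenium carbon is then attacked by the gold-bearing terminal carbon of the (Z)-alkenylgold, which forms the C(CH3)2–CH= bond and releases the catalyst; the closest known reaction type is the gold- or platinum-catalysed 1,5-hydride shift/cyclization (hydroalkylation) of alkynyl alkyl ethers, together with the acid-catalysed internal redox cyclization of ortho-alkoxy benzylidene malonates to chromans, but an aryl isopropyl ether adding across an ortho ethynyl group is not an established case. Ring D closes in a 6-endo-trig mode with respect to the oxocarbenium C=O bond, the alkenyl C=C bond also lying inside the new six-membered ring. No stereocentre is formed, and the cis geometry of C3=C4 follows from anti hydride/gold addition and is held by the ring. Three selectivities are needed: only the isopropoxy group can donate hydride, because the other oxygen beside the alkyne is a pivalate with no C–H on the atom bound to oxygen and too little nucleophilicity for oxyauration to a benzofuran; hydride goes to the internal alkyne carbon, because this is the carbon a 1,5-shift can reach and the one where positive charge is stabilised by the two oxygen-bearing ring carbons beside it; and closure occurs at the gold-bearing carbon (six-membered ring) and not at the benzylic carbon (five-membered ring via a gold carbene), because ipso attack leaves the charge as a benzylic, gold-coordinated cation and gives the conjugated chromene. Water is excluded so that alkyne hydration cannot compete, and the step is a pure isomerization of 6.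

Step 7
Reactants: 7 8-bromo-2,2-dimethyl-2H-chromen-5-yl pivalate
Product: 8 2,2-dimethyl-8-(4,4,5,5-tetramethyl-1,3,2-dioxaborolan-2-yl)-2H-chromen-5-yl pivalate
Conditions: bis(pinacolato)diboron, Pd(dppf)Cl2 (cat.), KOAc, 1,4-dioxane, 90 °C
Reagents that add atoms: bis(pinacolato)diboron, CC1(C)OB(OC1(C)C)B1OC(C)(C)C(C)(C)O1
Why: Miyaura borylation of the aryl bromide under weakly basic conditions that leave the aryl ester and the chromene olefin untouched.

Step 8
Reactants: 9 2,4,6-trihydroxyacetophenone
Product: 10 1-[2,4,6-trihydroxy-3,5-bis(3-methylbut-2-en-1-yl)phenyl]ethan-1-one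
Conditions: prenyl bromide (2.2 equiv), KOH (10% aq), 0 °C → rt
Reagents that add atoms: prenyl bromide (1-bromo-3-methylbut-2-ene), CC(C)=CCBr
Why: Double C-alkylation of the phloroglucinol-type phenoxide at its two free ring carbons, favoured over O-alkylation in aqueous base, with SN2 attack at the primary carbon keeping the linear prenyl unit.

Step 9
Reactants: 10 1-[2,4,6-trihydroxy-3,5-bis(3-methylbut-2-en-1-yl)phenyl]ethan-1-one
Product: 11 1-[2-hydroxy-4,6-bis(methoxymethoxy)-3,5-bis(3-methylbut-2-en-1-yl)phenyl]ethan-1-one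
Conditions: MOMCl (2.3 equiv), iPr2NEt, CH2Cl2, 0 °C → rt
Reagents that add atoms: chloromethyl methyl ether, COCCl
Why: MOM ether formation stops at the bis-ether because, once one ortho hydroxyl is etherified, the other is held in a hydrogen bond to the ketone and stays free for chromone formation.

Step 10
Reactants: 11 1-[2-hydroxy-4,6-bis(methoxymethoxy)-3,5-bis(3-methylbut-2-en-1-yl)phenyl]ethan-1-one
Product: 12 (E)-3-(dimethylamino)-1-[2-hydroxy-4,6-bis(methoxymethoxy)-3,5-bis(3-methylbut-2-en-1-yl)phenyl]prop-2-en-1-one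
Conditions: Me2NCH(OMe)2, toluene, 90 °C
Reagents that add atoms: N,N-dimethylformamide dimethyl acetal, COC(OC)N(C)C
Why: Condensation of the methyl ketone with the amide acetal gives the thermodynamically preferred E-enaminone.

Step 11
Reactants: 12 (E)-3-(dimethylamino)-1-[2-hydroxy-4,6-bis(methoxymethoxy)-3,5-bis(3-methylbut-2-en-1-yl)phenyl]prop-2-en-1-one
Product: 13 3-iodo-5,7-bis(methoxymethoxy)-6,8-bis(3-methylbut-2-en-1-yl)-4H-chromen-4-one
Conditions: I2 (1.1 equiv), pyridine, CHCl3, 0 °C → rt
Reagents that add atoms: iodine, II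
Why: Iodocyclization of an ortho-hydroxyaryl enaminone to a 3-iodochromone: iodination of the enaminone α-carbon, which is far more nucleophilic than the prenyl olefins, then 6-endo addition–elimination by the phenol with loss of dimethylamine.

Step 12
Reactants: 13 3-iodo-5,7-bis(methoxymethoxy)-6,8-bis(3-methylbut-2-en-1-yl)-4H-chromen-4-one; 8 2,2-dimethyl-8-(4,4,5,5-tetramethyl-1,3,2-dioxaborolan-2-yl)-2H-chromen-5-yl pivalate
Product: 14 8-[5,7-bis(methoxymethoxy)-6,8-bis(3-methylbut-2-en-1-yl)-4-oxo-4H-chromen-3-yl]-2,2-dimethyl-2H-chromen-5-yl pivalate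
Conditions: Pd(OAc)2 (5 mol %), SPhos (10 mol %), K3PO4, toluene/H2O (10:1), 80 °C
Reagents that add atoms: none
Why: Suzuki–Miyaura coupling of a 3-iodochromone with an ortho-alkoxy arylboronate, the usual isoflavone-forming C3–C1′ union, with a bulky electron-rich phosphine to cope with the ortho substituents.

Step 13
Reactants: 14 8-[5,7-bis(methoxymethoxy)-6,8-bis(3-methylbut-2-en-1-yl)-4-oxo-4H-chromen-3-yl]-2,2-dimethyl-2H-chromen-5-yl pivalate
Product: 15 3-(5-hydroxy-2,2-dimethyl-2H-chromen-8-yl)-5,7-bis(methoxymethoxy)-6,8-bis(3-methylbut-2-en-1-yl)-4H-chromen-4-one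
Conditions: K2CO3 (cat.), MeOH/THF, rt
Reagents that add atoms: none
Why: Base-catalysed transesterification of the aryl pivalate with methanol frees the ring-B phenol without touching the MOM ethers or the chromone.

Step 14
Reactants: 15 3-(5-hydroxy-2,2-dimethyl-2H-chromen-8-yl)-5,7-bis(methoxymethoxy)-6,8-bis(3-methylbut-2-en-1-yl)-4H-chromen-4-one
Product: 16 Kanzonol L
Conditions: HCl (3 M aq)/MeOH, 40 °C
Reagents that add atoms: none
Why: Acid-catalysed acetal exchange removes both MOM groups under conditions mild enough that the prenyl groups should not cyclize onto the neighbouring phenols.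

**Compound list**
1 | 2-iodoresorcinol (2-iodobenzene-1,3-diol) | Oc1cccc(O)c1I | starting material
2 | 2-iodo-3-isopropoxyphenol | CC(C)Oc1cccc(O)c1I | intermediate
3 | 4-bromo-2-iodo-3-isopropoxyphenol | CC(C)Oc1c(Br)ccc(O)c1I | intermediate
4 | 4-bromo-2-iodo-3-isopropoxyphenyl pivalate | CC(C)Oc1c(Br)ccc(OC(=O)C(C)(C)C)c1I | intermediate
5 | 4-bromo-3-isopropoxy-2-[(trimethylsilyl)ethynyl]phenyl pivalate | CC(C)Oc1c(Br)ccc(OC(=O)C(C)(C)C)c1C#C[Si](C)(C)C | intermediate
6 | 4-bromo-2-ethynyl-3-isopropoxyphenyl pivalate | CC(C)Oc1c(Br)ccc(OC(=O)C(C)(C)C)c1C#C | intermediate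
7 | 8-bromo-2,2-dimethyl-2H-chromen-5-yl pivalate | CC1(C)C=Cc2c(OC(=O)C(C)(C)C)ccc(Br)c2O1 | intermediate
8 | 2,2-dimethyl-8-(4,4,5,5-tetramethyl-1,3,2-dioxaborolan-2-yl)-2H-chromen-5-yl pivalate | CC1(C)C=Cc2c(OC(=O)C(C)(C)C)ccc(B3OC(C)(C)C(C)(C)O3)c2O1 | intermediate
9 | 2,4,6-trihydroxyacetophenone | CC(=O)c1c(O)cc(O)cc1O | starting material
10 | 1-[2,4,6-trihydroxy-3,5-bis(3-methylbut-2-en-1-yl)phenyl]ethan-1-one | CC(=O)c1c(O)c(CC=C(C)C)c(O)c(CC=C(C)C)c1O | intermediate
11 | 1-[2-hydroxy-4,6-bis(methoxymethoxy)-3,5-bis(3-methylbut-2-en-1-yl)phenyl]ethan-1-one | CC(=O)c1c(O)c(CC=C(C)C)c(OCOC)c(CC=C(C)C)c1OCOC | intermediate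
12 | (E)-3-(dimethylamino)-1-[2-hydroxy-4,6-bis(methoxymethoxy)-3,5-bis(3-methylbut-2-en-1-yl)phenyl]prop-2-en-1-one | CN(C)/C=C/C(=O)c1c(O)c(CC=C(C)C)c(OCOC)c(CC=C(C)C)c1OCOC | intermediate
13 | 3-iodo-5,7-bis(methoxymethoxy)-6,8-bis(3-methylbut-2-en-1-yl)-4H-chromen-4-one | O=c1c(I)coc2c1c(OCOC)c(CC=C(C)C)c(OCOC)c2CC=C(C)C | intermediate
14 | 8-[5,7-bis(methoxymethoxy)-6,8-bis(3-methylbut-2-en-1-yl)-4-oxo-4H-chromen-3-yl]-2,2-dimethyl-2H-chromen-5-yl pivalate | O=c1c(-c3ccc(OC(=O)C(C)(C)C)c4c3OC(C)(C)C=C4)coc2c1c(OCOC)c(CC=C(C)C)c(OCOC)c2CC=C(C)C | intermediate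
15 | 3-(5-hydroxy-2,2-dimethyl-2H-chromen-8-yl)-5,7-bis(methoxymethoxy)-6,8-bis(3-methylbut-2-en-1-yl)-4H-chromen-4-one | O=c1c(-c3ccc(O)c4c3OC(C)(C)C=C4)coc2c1c(OCOC)c(CC=C(C)C)c(OCOC)c2CC=C(C)C | intermediate
16 | Kanzonol L, 5,7-dihydroxy-3-(5-hydroxy-2,2-dimethyl-2H-chromen-8-yl)-6,8-bis(3-methylbut-2-en-1-yl)-4H-chromen-4-one | CC(C)=CCc1c(O)c(CC=C(C)C)c2occ(-c3ccc(O)c4c3OC(C)(C)C=C4)c(=O)c2c1O | target

**Step count**
Total steps: 14. Longest linear sequence: 10 steps (steps 1–7, then 12–14); the ring A/C fragment takes steps 8–11.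

**Three steps most likely to fail**

Step 6 (proposed new method). The hydride transfer may be too slow, so that other pathways take over: attack of the ether oxygen on the gold-bound alkyne with loss of the isopropyl group (benzofuran formation), capture of the alkyne by the pivalate carbonyl followed by hydrolysis, or closure at the benzylic carbon to a five-membered ring. The fallback uses known chemistry and closes ring D at O1–C2 instead; it sets out from 1 and comes back at 7. Heck reaction of 1 with 2-methylbut-3-en-2-ol (Pd(OAc)2, Et3N, DMF, 90 °C) should give 2-[(E)-3-hydroxy-3-methylbut-1-en-1-yl]benzene-1,3-diol F1. Acid-catalysed cyclodehydration through the allyl cation (TsOH cat., toluene, 50 °C; either hydroxyl gives the same ring) should give 2,2-dimethyl-2H-chromen-5-ol F2. Bromination para to the hydroxyl (N-bromosuccinimide, MeCN, −20 °C) should give 8-bromo-2,2-dimethyl-2H-chromen-5-ol F3, and pivaloylation (pivaloyl chloride, Et3N, CH2Cl2) then gives 7.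

Step 11. Electrophilic iodine may attack the electron-rich prenyl double bonds (iodoetherification with loss of a MOM group) in competition with iodination of the enaminone. The fallback avoids electrophilic halogen and builds ring C from a deoxybenzoin; it sets out from 11, uses bromide 7 as partner, and comes back at 16. Etherification of the last hydroxyl (MOMCl, NaH, DMF) should give 1-[2,4,6-tris(methoxymethoxy)-3,5-bis(3-methylbut-2-en-1-yl)phenyl]ethan-1-one F4. Palladium-catalysed ketone α-arylation with 7 (Pd2(dba)3, XPhos, K3PO4, toluene, 90 °C) should give 8-{2-oxo-2-[2,4,6-tris(methoxymethoxy)-3,5-bis(3-methylbut-2-en-1-yl)phenyl]ethyl}-2,2-dimethyl-2H-chromen-5-yl pivalate F5. Condensation with Me2NCH(OMe)2 (toluene, 90 °C) should give 8-{(E)-1-(dimethylamino)-3-oxo-3-[2,4,6-tris(methoxymethoxy)-3,5-bis(3-methylbut-2-en-1-yl)phenyl]prop-1-en-2-yl}-2,2-dimethyl-2H-chromen-5-yl pivalate F6, whose olefin geometry is immaterial. HCl/MeOH (40 °C) should remove the three MOM groups, and a freed ortho hydroxyl then closes ring C with loss of dimethylamine to give 8-[5,7-dihydroxy-6,8-bis(3-methylbut-2-en-1-yl)-4-oxo-4H-chromen-3-yl]-2,2-dimethyl-2H-chromen-5-yl pivalate F7. Methanolysis (K2CO3 cat., MeOH) gives 16.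

Step 2. Bromination may go ortho instead of para to the hydroxyl, or ipso at the iodine-bearing carbon with halogen scrambling. The fallback fixes the bromine position by symmetry and tells the two hydroxyls apart by hindrance; it sets out from 1 and comes back at 4. Bromination of 1 (N-bromosuccinimide 1.0 equiv, MeCN, −20 °C) can give only one mono-bromide, 4-bromo-2-iodobenzene-1,3-diol F8. Acylation of the less hindered hydroxyl, the one not flanked by bromine (pivaloyl chloride 1.0 equiv, pyridine, CH2Cl2, −40 °C), should give 4-bromo-3-hydroxy-2-iodophenyl pivalate F9. Mitsunobu etherification with propan-2-ol (PPh3, diisopropyl azodicarboxylate, THF) gives 4.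

**Further compounds**
F1 | step 6 | 2-[(E)-3-hydroxy-3-methylbut-1-en-1-yl]benzene-1,3-diol | CC(C)(O)/C=C/c1c(O)cccc1O
F2 | step 6 | 2,2-dimethyl-2H-chromen-5-ol | CC1(C)C=Cc2c(O)cccc2O1
F3 | step 6 | 8-bromo-2,2-dimethyl-2H-chromen-5-ol | CC1(C)C=Cc2c(O)ccc(Br)c2O1
F4 | step 11 | 1-[2,4,6-tris(methoxymethoxy)-3,5-bis(3-methylbut-2-en-1-yl)phenyl]ethan-1-one | CC(=O)c1c(OCOC)c(CC=C(C)C)c(OCOC)c(CC=C(C)C)c1OCOC
F5 | step 11 | 8-{2-oxo-2-[2,4,6-tris(methoxymethoxy)-3,5-bis(3-methylbut-2-en-1-yl)phenyl]ethyl}-2,2-dimethyl-2H-chromen-5-yl pivalate | O=C(Cc1ccc(OC(=O)C(C)(C)C)c2c1OC(C)(C)C=C2)c1c(OCOC)c(CC=C(C)C)c(OCOC)c(CC=C(C)C)c1OCOC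
F6 | step 11 | 8-{(E)-1-(dimethylamino)-3-oxo-3-[2,4,6-tris(methoxymethoxy)-3,5-bis(3-methylbut-2-en-1-yl)phenyl]prop-1-en-2-yl}-2,2-dimethyl-2H-chromen-5-yl pivalate | CN(C)/C=C(\c1ccc(OC(=O)C(C)(C)C)c2c1OC(C)(C)C=C2)C(=O)c1c(OCOC)c(CC=C(C)C)c(OCOC)c(CC=C(C)C)c1OCOC
F7 | step 11 | 8-[5,7-dihydroxy-6,8-bis(3-methylbut-2-en-1-yl)-4-oxo-4H-chromen-3-yl]-2,2-dimethyl-2H-chromen-5-yl pivalate | CC(C)=CCc1c(O)c(CC=C(C)C)c2occ(-c3ccc(OC(=O)C(C)(C)C)c4c3OC(C)(C)C=C4)c(=O)c2c1O
F8 | step 2 | 4-bromo-2-iodobenzene-1,3-diol | Oc1ccc(Br)c(O)c1I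
F9 | step 2 | 4-bromo-3-hydroxy-2-iodophenyl pivalate | CC(C)(C)C(=O)Oc1ccc(Br)c(O)c1I
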